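# Proposed total synthesis of CNP0309601.0 by building ring D around the ring E ether oxygen

## The problem

CNP0309601.0 is an achiral, linear octamer of phloroglucinol- and pyrogallol-type rings, lettered A to H from the 2,4,6-trihydroxyphenyl end to the 3,4,5-trihydroxyphenyl end. Seven diaryl ether oxygens join the rings and twenty-one hydroxyls are free. There is no stereocentre and no configurationally stable axis, so nothing has to be controlled stereochemically. The task is constitutional: each ether must join the right pair of carbons in rings that differ only in oxygenation pattern.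

In six of the seven ethers (A–B, B–C, C–D, E–F, F–G, G–H) at least one of the two carbons has no more than one ortho substituent. These can be made by arylating a phenol if the partners are chosen well. The D–E ether is the exception. Its ring D carbon lies between two hydroxyl-bearing carbons, and its ring E carbon lies between an aryloxy-bearing and a hydroxyl-bearing carbon, so four ortho substituents surround the oxygen whichever ring supplies the phenol.

The free polyphenol is air-sensitive, above all as phenoxide, and its phloroglucinol rings are carbon nucleophiles. All hydroxyls therefore travel as methyl ethers and are released in a last, non-oxidative step.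

The feature that makes the key step possible is that ring D is a phloroglucinol whose ring E oxygen sits on the carbon between two of its three oxygenated carbons. Those three carbons are the skeleton of a 2-aryloxymalonate. The other three, with the third oxygen in the middle, are the skeleton of a 3-oxoglutarate. Ring D can thus be assembled around an oxygen that was attached to an sp3 carbon.

## Retrosynthesis

**35 from 34.** The twenty-one O–methyl bonds of target 35 are cut last, giving the permethyl ether 34. Methyl is preferred to benzyl because every ring can then be bought with its oxygens already in place (1, 2, 6, 10, 26, 28). The forward step must cleave all methyl ethers without touching the seven aryl–O–aryl bonds, which BBr3 does.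

**34 from 25 and 33.** The C–D ether is cut on the ring D side, giving aryl triflate 25 (rings D to H) and trimer phenol 33 (rings A to C). This cut divides the octamer five plus three. It places the crowded carbon of ring C on the phenol and the electrophile on the ring D carbon flanked by two CH groups. Cutting A–B or B–C instead would lengthen the linear sequence, and D–E cannot be cut this way at all. The forward reaction is a Pd(OAc)2/biarylphosphine C–O coupling of a di-ortho-substituted phenol with an electron-rich triflate.

**25 from 20.** Triflate 25 comes from monotriflate 24 by methylation, and 24 from triol 23 by sulfonylation of the one hydroxyl that is not next to the aryloxy group. Triol 23 is the product of saponification and double decarboxylation of diester 20. The two ester groups of 20 are traceless activating groups left by the ring synthesis. The forward demands are a site-selective O-sulfonylation and a classical phloroglucinol carboxylate decarboxylation.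

**20 from 17 and 18 (key disconnection).** Ring D of 20 is opened at the two C–C bonds that join each hydroxyl-bearing carbon next to the aryloxy carbon to its ester-bearing neighbour.

- This gives dimethyl 2-aryloxymalonate 17 and dimethyl 3-oxoglutarate 18.
- The neighbouring cut, the D–E aryl–oxygen bond, would need a coupling of two di-ortho-substituted partners and is not credible.
- Other three-plus-three partitions of ring D give unsymmetrical pieces and regiochemical ambiguity. Both 17 and 18 are symmetric, so only one ring can form.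
- One ring, two C–C bonds and the most hindered ether disappear together.
- The forward reaction must acylate carbon twice, with the malonate acting only as the acyl donor.

**17 from 15 and 16.** The sp3 C–O bond of 17 is cut to tetramer phenol 15 and dimethyl chloromalonate 16. An SN2 alkylation is far less sensitive to the two ortho substituents of 15 than any arylation.

**15 from 9 and 12.** The hydroxyl of 15 is traced to the formyl group of aldehyde 13 (Dakin oxidation). The E–F ether of 13 is cut to trimer phenol 9 and bromoaldehyde 12. The formyl group activates the ortho bromide for Ullmann coupling and then becomes the oxygen. Bromoaldehyde 12 comes from 5-bromo-1,2,3-trimethoxybenzene 10 by formylation at the only free position type.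

**9 from 5 and 6; 5 from 1 and 2.** The same two-step logic is repeated. Phenol 9 comes from aldehyde 7, made from dimer phenol 5 and 3-bromo-4,5-dimethoxybenzaldehyde 6. Phenol 5 comes from aldehyde 3, made from 2-bromo-3,4,5-trimethoxybenzaldehyde 1 and 3,4,5-trimethoxyphenol 2. Only in 1 does the crowded carbon carry the bromide. There the ortho formyl group compensates and the partner phenol 2 is unhindered.

**33 from 30 and 12; 30 from 27 and 28.** Phenol 33 comes from aldehyde 31 by Dakin oxidation, and 31 from dimer phenol 30 and the same bromoaldehyde 12. Phenol 30 is unmasked from benzyl ether 29, made from the hindered phenol 2,4,6-trimethoxyphenol 28 and the unhindered bromide 27. Bromide 27 is the benzyl ether of 4-bromo-2,6-dimethoxyphenol 26. The benzyl group stops 26 from condensing with itself.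

## Roads not taken

**Alternative 1: fourfold Dakin oxidation.**
- Cut: four aryl C–OH bonds (the middle oxygen of the oxygen triads of rings C, G and H and the corresponding oxygen of ring E) are traced back to formyl groups in the tetra-aldehyde A1.
- Forward step: a peracid, then methanolic base, exchanges each formyl carbon for oxygen and gives tetraphenol A2.
- Merits: the formyl groups withdraw electrons during assembly, which eases the ether couplings and protects the rings from oxidation. One of them is para to the crowded ring E ether carbon and could in principle support an SNAr reaction there. A2 needs no re-protection before the final demethylation.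
- Weak points: four Baeyer–Villiger events must all go by aryl migration on a 21-oxygen substrate whose ring A is itself attacked by peracids, so mixtures of partly oxidised material are likely. The D–E ether still has to be made by aryl–oxygen bond formation between two di-ortho-substituted carbons on a ring deactivated for SNAr by three alkoxy groups.
- Comparison: Alternative 1 is more economical at the end, since four oxygens arrive in one operation. The chosen plan uses the same formyl-to-hydroxyl exchange, but one aldehyde at a time on dimers to tetramers where chemoselectivity is not in question. It also removes the D–E bond from coupling chemistry altogether.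

**Alternative 2: squarate ring expansion for ring C.**
- Cut: two C–C bonds of ring C.
- Forward step: heating cyclobutenone A3 opens it to a dienylketene, whose 6π electrocyclisation gives the A-B-C phenol A4.
- Merits: every oxygen of the pentaoxygenated ring C is placed by connectivity and the two free positions are differentiated (phenol versus silyl ether). The crowded B–C ether oxygen is attached to a vinyl carbon and is not made by arylation.
- Weak points: A3 needs a 1-aryloxyvinyl metal reagent from a very electron-rich aryl vinyl ether, addition to a squarate, silylation and thermolysis. The free phenol of A4 must be methylated, and the crowded ring C oxygen must still be arylated after desilylation. The D–E junction is untouched.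
- Comparison: Alternative 2 is better in regiochemical certainty and avoids one coupling of a di-ortho-substituted phenol (30 with 12 in the chosen route). The chosen plan makes the same ring in two steps from 12 and uses its one ring synthesis where no coupling alternative exists.

**Alternative 3: Danheiser benzannulation for ring F.**
- Cut: the ring F bonds flanking two alkyne carbons.
- Forward step: the ethynyl ether A5 of the G-H phenol and 2,3-dimethoxycyclobutenone A6 are heated together. The vinylketene adds to the alkyne and electrocyclisation gives the F-G-H phenol A7, which is the same compound as 9.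
- Merits: complete regiocontrol, and the phenol needed for the next coupling is formed directly. The Ullmann coupling of 5 with 6 and the Baeyer–Villiger oxidation of the 3,4,5-trioxygenated aldehyde 7 (the least favourable oxidation of the chosen route) are both avoided.
- Weak points: A5 needs an aryl ethynyl ether synthesis in the presence of many methoxy groups, and A6 is not a catalogue compound. Ring F carries the two least hindered ethers of the molecule, so a de novo ring synthesis is spent where ordinary couplings suffice.
- Comparison: Alternative 3 is at least as good as the chosen route in selectivity for this fragment. The chosen route reaches the same compound 9 in four steps from purchased materials and reserves ring construction for ring D.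

Key step: step 9

Remark on the chemistry: the target has no stereocentre and its diaryl ether axes are assumed to rotate freely, so no SMILES string carries stereodescriptors; dimethyl chloromalonate is used in place of the bromo ester to avoid bromine transfer to the electron-rich phenoxide.

Shorthand in names: Ar is the aryl residue of phenol 15, that is 6-{3,4-dimethoxy-5-[3,4,5-trimethoxy-2-(3,4,5-trimethoxyphenoxy)phenoxy]phenoxy}-2,3,4-trimethoxyphenyl.

## Route

Step 1
Reactants: 1 2-bromo-3,4,5-trimethoxybenzaldehyde; 2 3,4,5-trimethoxyphenol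
Product: 3 3,4,5-trimethoxy-2-(3,4,5-trimethoxyphenoxy)benzaldehyde (G-H aldehyde)
Conditions: CuI (10 mol %), picolinic acid (20 mol %), K3PO4, DMSO, 90 °C, argon
Reagents that add atoms: none
Why: Ullmann diaryl ether synthesis with an unhindered phenoxide; the ortho formyl group activates the flanked bromide and is the later source of the ring G oxygen.

Step 2
Reactants: 3 G-H aldehyde
Product: 5 3,4,5-trimethoxy-2-(3,4,5-trimethoxyphenoxy)phenol (G-H phenol), via aryl formate 4 (not isolated)
Conditions: 30% H2O2, H2SO4 (cat.), MeOH, rt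
Reagents that add atoms: hydrogen peroxide, OO
Why: Acid-catalysed Dakin oxidation (Baeyer–Villiger aryl migration in the perhydrate); the ortho aryloxy and para methoxy groups favour aryl over hydride migration, and the formate is methanolysed in the same flask.

Step 3
Reactants: 5 G-H phenol; 6 3-bromo-4,5-dimethoxybenzaldehyde
Product: 7 3,4-dimethoxy-5-[3,4,5-trimethoxy-2-(3,4,5-trimethoxyphenoxy)phenoxy]benzaldehyde (F-G-H aldehyde)
Conditions: CuI (10 mol %), picolinic acid (20 mol %), K3PO4, DMSO, 100 °C, argon
Reagents that add atoms: none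
Why: Ullmann diaryl ether synthesis in which each partner has a single ortho substituent, within the scope of the CuI–picolinic acid system; the aldehyde is inert to these conditions.

Step 4
Reactants: 7 F-G-H aldehyde
Product: 9 3,4-dimethoxy-5-[3,4,5-trimethoxy-2-(3,4,5-trimethoxyphenoxy)phenoxy]phenol (F-G-H phenol), via aryl formate 8 (not isolated)
Conditions: mCPBA, CH2Cl2, 0 °C to rt; then K2CO3 (cat.), MeOH
Reagents that add atoms: 3-chloroperoxybenzoic acid (mCPBA), OOC(=O)c1cccc(Cl)c1
Why: Baeyer–Villiger oxidation; with only a para methoxy donor the peracid is needed, as in the known conversion of 3,4,5-trimethoxybenzaldehyde into its phenol, and the formate is cleaved by methanolysis.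

Step 5
Reactants: 10 5-bromo-1,2,3-trimethoxybenzene
Product: 12 6-bromo-2,3,4-trimethoxybenzaldehyde, via chloro ether 11 (not isolated)
Conditions: Cl2CHOMe, TiCl4, CH2Cl2, −10 to 0 °C; then H2O
Reagents that add atoms: dichloromethyl methyl ether, COC(Cl)Cl; water, O
Why: Rieche formylation; the only free positions are the two equivalent ones ortho to bromine and para to a methoxy group, so a single regioisomer can form.

Step 6
Reactants: 9 F-G-H phenol; 12 6-bromo-2,3,4-trimethoxybenzaldehyde
Product: 13 6-{3,4-dimethoxy-5-[3,4,5-trimethoxy-2-(3,4,5-trimethoxyphenoxy)phenoxy]phenoxy}-2,3,4-trimethoxybenzaldehyde (E-F-G-H aldehyde)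
Conditions: CuI (10 mol %), picolinic acid (20 mol %), K3PO4, DMSO, 90 °C, argon
Reagents that add atoms: none
Why: Ullmann coupling of a phenol without ortho substituents with a bromide activated by its ortho formyl group; the formyl group marks the carbon that will carry the crowded ring E oxygen.

Step 7
Reactants: 13 E-F-G-H aldehyde
Product: 15 6-{3,4-dimethoxy-5-[3,4,5-trimethoxy-2-(3,4,5-trimethoxyphenoxy)phenoxy]phenoxy}-2,3,4-trimethoxyphenol (E-F-G-H phenol, ArOH), via aryl formate 14 (not isolated)
Conditions: 30% H2O2, H2SO4 (cat.), MeOH, rt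
Reagents that add atoms: hydrogen peroxide, OO
Why: Acid-catalysed Dakin oxidation; the formyl group lies between an aryloxy and a methoxy group with a para methoxy group, the pattern of 2,4,6-trialkoxybenzaldehydes that undergo this exchange readily.

Step 8
Reactants: 15 E-F-G-H phenol; 16 dimethyl 2-chloromalonate
Product: 17 dimethyl 2-(ArO)malonate
Conditions: K2CO3, DMF, 50 °C, argon
Reagents that add atoms: none
Why: Williamson-type O-alkylation of a phenoxide with an α-halomalonate, an SN2 reaction at sp3 carbon that tolerates the two ortho substituents of 15; it has direct precedent in the alkylation of ortho-alkoxyphenols with dimethyl chloromalonate.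

Step 9
Reactants: 17 dimethyl 2-(ArO)malonate; 18 dimethyl 3-oxoglutarate
Product: 20 dimethyl 2,4,6-trihydroxy-5-(ArO)benzene-1,3-dicarboxylate (ring D formed), via open-chain tetracarbonyl ester 19 (not isolated)
Conditions: 18 (4 equiv), Mg(OMe)2 (2 equiv), MeOH then toluene, 110 °C, MeOH distilled off; then 1 M HCl
Reagents that add atoms: none
Why: Proposed new method: the closest known reactions are the alkoxide-mediated condensation of dialkyl malonates with dialkyl 3-oxoglutarates to 2,4,6-trihydroxyisophthalates and the Mg(OMe)2-induced Claisen cyclisation of 3,5,7-triketo esters to acylphloroglucinols, whereas a 2-aryloxymalonate that may act only as the double acyl donor has not been used. Because 18 is the stronger carbon acid the base resides on it, and its magnesium enolate attacks one ester carbonyl of largely un-ionised 17 (intermolecular Claisen condensation, loss of methoxide) to give the open tetracarbonyl chain 19. The remaining CH2 of 19 is then deprotonated and acylated by the second ester of the aryloxymalonate unit in a 6-exo-trig Dieckmann-type closure of ring D, and loss of methanol followed by enolisation gives the aromatic phenoxide of 20. No stereocentre is created. The selectivity required is carbon over oxygen acylation: chelation of the enolate oxygens to Mg2+ leaves carbon as the free nucleophilic site, and a 2-pyranone formed by O-acylation is reopened by methoxide while the aromatic phenoxide is not, so the carbocycle is the thermodynamic sink. Closure through the aryloxy-bearing carbon onto an oxoglutarate ester would give a quaternary, non-aromatisable trione that reverts by retro-Claisen cleavage. Both partners are symmetric, so only one constitution can form, and continuous removal of methanol drives both acylations. The ring E oxygen enters on the sp3 carbon of 17, so the ether with four ortho substituents is never made by aryl–oxygen coupling.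

Step 10
Reactants: 20 ring D diester
Product: 23 2-(ArO)benzene-1,3,5-triol, via diacid 21 (not isolated), via monoacid 22 (not isolated)
Conditions: 2 M NaOH (degassed), H2O–MeOH, reflux, argon; then 2 M HCl, 60 °C
Reagents that add atoms: none
Why: Saponification followed by decarboxylation of the 2,4,6-trihydroxybenzoic acids through their keto tautomers (β-keto acid type), the classical passage from phloroglucinol carboxylates to phloroglucinols; aryl and methyl ethers are inert.

Step 11
Reactants: 23 2-(ArO)benzene-1,3,5-triol
Product: 24 3,5-dihydroxy-4-(ArO)phenyl trifluoromethanesulfonate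
Conditions: PhNTf2 (1.0 equiv), iPr2NEt (1.2 equiv), CH2Cl2, 0 °C to rt
Reagents that add atoms: N-phenylbis(trifluoromethanesulfonimide), O=S(=O)(N(c1ccccc1)S(=O)(=O)C(F)(F)F)C(F)(F)F
Why: Chemoselective O-sulfonylation; the two hydroxyls next to the aryloxy group lie under the ortho substituents of the twisted ring E and are hydrogen-bonded to the ether oxygen, so the bulky, mild triflyl donor should react at the exposed para hydroxyl, and one equivalent limits double reaction.

Step 12
Reactants: 24 monotriflate
Product: 25 3,5-dimethoxy-4-(ArO)phenyl trifluoromethanesulfonate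
Conditions: MeI, K2CO3, acetone, 45 °C
Reagents that add atoms: iodomethane, CI
Why: Williamson methylation of the two remaining phenols, which is insensitive to their crowding; aryl triflates are stable to carbonate in acetone.

Step 13
Reactants: 26 4-bromo-2,6-dimethoxyphenol
Product: 27 2-(benzyloxy)-5-bromo-1,3-dimethoxybenzene
Conditions: BnBr, K2CO3, DMF, rt
Reagents that add atoms: benzyl bromide, BrCc1ccccc1
Why: Williamson benzylation; the benzyl ether keeps the bromophenol from condensing with itself in the next step and is removable without touching methyl ethers.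

Step 14
Reactants: 27 2-(benzyloxy)-5-bromo-1,3-dimethoxybenzene; 28 2,4,6-trimethoxyphenol
Product: 29 2-(benzyloxy)-1,3-dimethoxy-5-(2,4,6-trimethoxyphenoxy)benzene
Conditions: CuI (10 mol %), picolinic acid (20 mol %), K3PO4, DMSO, 105 °C, argon
Reagents that add atoms: none
Why: Ullmann diaryl ether synthesis with the di-ortho-substituted phenol as nucleophile and a bromide without ortho substituents, the pairing for which the CuI–picolinic acid system is suited.

Step 15
Reactants: 29 A-B benzyl ether
Product: 30 2,6-dimethoxy-4-(2,4,6-trimethoxyphenoxy)phenol (A-B phenol)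
Conditions: H2 (1 atm), 10% Pd/C, EtOAc–MeOH, rt
Reagents that add atoms: none
Why: Hydrogenolysis of the benzyl ether; aryl methyl ethers and the diaryl ether are inert to H2 over Pd/C.

Step 16
Reactants: 30 A-B phenol; 12 6-bromo-2,3,4-trimethoxybenzaldehyde
Product: 31 6-[2,6-dimethoxy-4-(2,4,6-trimethoxyphenoxy)phenoxy]-2,3,4-trimethoxybenzaldehyde (A-B-C aldehyde)
Conditions: CuI (10 mol %), picolinic acid (20 mol %), K3PO4, DMSO, 100 °C, argon
Reagents that add atoms: none
Why: Ullmann coupling of the hindered phenol 30 with a bromide that has one ortho substituent, the activating formyl group.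

Step 17
Reactants: 31 A-B-C aldehyde
Product: 33 6-[2,6-dimethoxy-4-(2,4,6-trimethoxyphenoxy)phenoxy]-2,3,4-trimethoxyphenol (A-B-C phenol), via aryl formate 32 (not isolated)
Conditions: 30% H2O2, H2SO4 (cat.), MeOH, rt
Reagents that add atoms: hydrogen peroxide, OO
Why: Acid-catalysed Dakin oxidation of a 2,6-dioxygenated benzaldehyde; H2O2 is used in place of a peracid to spare the phloroglucinol-type ring A.

Step 18
Reactants: 25 ring D–H triflate; 33 A-B-C phenol
Product: 34 henicosa-O-methyl ether of CNP0309601.0 (permethylated octamer)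
Conditions: Pd(OAc)2 (5 mol %), 2-(di-tert-butylphosphino)-2′,4′,6′-triisopropylbiphenyl (10 mol %), K3PO4, toluene, 100 °C
Reagents that add atoms: none
Why: Buchwald–Hartwig-type C–O coupling: oxidative addition of the unhindered aryl triflate to zerovalent palladium, exchange with the phenoxide of 33 and reductive elimination, which the bulky biarylphosphine promotes for di-ortho-substituted phenoxides; ring D carries no free hydroxyl that could compete.

Step 19
Reactants: 34 permethylated octamer
Product: 35 CNP0309601.0
Conditions: BBr3 (40 equiv), CH2Cl2, −78 °C to rt; then MeOH, H2O; argon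
Reagents that add atoms: none
Why: Lewis acid-mediated cleavage of all twenty-one aryl methyl ethers by bromide attack on the methyl group of the boron-complexed ether; the diaryl ether bonds offer no carbon open to SN2 attack. The aryloxyboron species formed are an undefined mixture hydrolysed on quench and carry no number.

## Compound list

1 | 2-bromo-3,4,5-trimethoxybenzaldehyde | O=Cc1cc(OC)c(OC)c(OC)c1Br | starting material
2 | 3,4,5-trimethoxyphenol | COc1cc(O)cc(OC)c1OC | starting material
3 | 3,4,5-trimethoxy-2-(3,4,5-trimethoxyphenoxy)benzaldehyde | O=Cc1cc(OC)c(OC)c(OC)c1Oc1cc(OC)c(OC)c(OC)c1 | intermediate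
4 | 3,4,5-trimethoxy-2-(3,4,5-trimethoxyphenoxy)phenyl formate | O=COc1cc(OC)c(OC)c(OC)c1Oc1cc(OC)c(OC)c(OC)c1 | intermediate (not isolated)
5 | 3,4,5-trimethoxy-2-(3,4,5-trimethoxyphenoxy)phenol | Oc1cc(OC)c(OC)c(OC)c1Oc1cc(OC)c(OC)c(OC)c1 | intermediate
6 | 3-bromo-4,5-dimethoxybenzaldehyde | O=Cc1cc(OC)c(OC)c(Br)c1 | starting material
7 | 3,4-dimethoxy-5-[3,4,5-trimethoxy-2-(3,4,5-trimethoxyphenoxy)phenoxy]benzaldehyde | O=Cc1cc(OC)c(OC)c(Oc2cc(OC)c(OC)c(OC)c2Oc2cc(OC)c(OC)c(OC)c2)c1 | intermediate
8 | 3,4-dimethoxy-5-[3,4,5-trimethoxy-2-(3,4,5-trimethoxyphenoxy)phenoxy]phenyl formate | O=COc1cc(OC)c(OC)c(Oc2cc(OC)c(OC)c(OC)c2Oc2cc(OC)c(OC)c(OC)c2)c1 | intermediate (not isolated)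
9 | 3,4-dimethoxy-5-[3,4,5-trimethoxy-2-(3,4,5-trimethoxyphenoxy)phenoxy]phenol | Oc1cc(OC)c(OC)c(Oc2cc(OC)c(OC)c(OC)c2Oc2cc(OC)c(OC)c(OC)c2)c1 | intermediate
10 | 5-bromo-1,2,3-trimethoxybenzene | COc1cc(Br)cc(OC)c1OC | starting material
11 | 1-bromo-2-[chloro(methoxy)methyl]-3,4,5-trimethoxybenzene | COC(Cl)c1c(Br)cc(OC)c(OC)c1OC | intermediate (not isolated)
12 | 6-bromo-2,3,4-trimethoxybenzaldehyde | O=Cc1c(Br)cc(OC)c(OC)c1OC | intermediate
13 | 6-{3,4-dimethoxy-5-[3,4,5-trimethoxy-2-(3,4,5-trimethoxyphenoxy)phenoxy]phenoxy}-2,3,4-trimethoxybenzaldehyde | O=Cc1c(Oc2cc(OC)c(OC)c(Oc3cc(OC)c(OC)c(OC)c3Oc3cc(OC)c(OC)c(OC)c3)c2)cc(OC)c(OC)c1OC | intermediate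
14 | 6-{3,4-dimethoxy-5-[3,4,5-trimethoxy-2-(3,4,5-trimethoxyphenoxy)phenoxy]phenoxy}-2,3,4-trimethoxyphenyl formate | O=COc1c(Oc2cc(OC)c(OC)c(Oc3cc(OC)c(OC)c(OC)c3Oc3cc(OC)c(OC)c(OC)c3)c2)cc(OC)c(OC)c1OC | intermediate (not isolated)
15 | 6-{3,4-dimethoxy-5-[3,4,5-trimethoxy-2-(3,4,5-trimethoxyphenoxy)phenoxy]phenoxy}-2,3,4-trimethoxyphenol (ArOH) | Oc1c(Oc2cc(OC)c(OC)c(Oc3cc(OC)c(OC)c(OC)c3Oc3cc(OC)c(OC)c(OC)c3)c2)cc(OC)c(OC)c1OC | intermediate
16 | dimethyl 2-chloromalonate | COC(=O)C(Cl)C(=O)OC | starting material
17 | dimethyl 2-(ArO)malonate | COC(=O)C(Oc1c(Oc2cc(OC)c(OC)c(Oc3cc(OC)c(OC)c(OC)c3Oc3cc(OC)c(OC)c(OC)c3)c2)cc(OC)c(OC)c1OC)C(=O)OC | intermediate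
18 | dimethyl 3-oxoglutarate (dimethyl 3-oxopentanedioate) | COC(=O)CC(=O)CC(=O)OC | starting material
19 | trimethyl 1-(ArO)-2,4-dioxopentane-1,3,5-tricarboxylate | COC(=O)C(Oc1c(Oc2cc(OC)c(OC)c(Oc3cc(OC)c(OC)c(OC)c3Oc3cc(OC)c(OC)c(OC)c3)c2)cc(OC)c(OC)c1OC)C(=O)C(C(=O)OC)C(=O)CC(=O)OC | intermediate (not isolated)
20 | dimethyl 2,4,6-trihydroxy-5-(ArO)benzene-1,3-dicarboxylate | COC(=O)c1c(O)c(C(=O)OC)c(O)c(Oc4c(Oc5cc(OC)c(OC)c(Oc6cc(OC)c(OC)c(OC)c6Oc6cc(OC)c(OC)c(OC)c6)c5)cc(OC)c(OC)c4OC)c1O | intermediate
21 | 2,4,6-trihydroxy-5-(ArO)benzene-1,3-dicarboxylic acid | OC(=O)c1c(O)c(C(=O)O)c(O)c(Oc4c(Oc5cc(OC)c(OC)c(Oc6cc(OC)c(OC)c(OC)c6Oc6cc(OC)c(OC)c(OC)c6)c5)cc(OC)c(OC)c4OC)c1O | intermediate (not isolated)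
22 | 2,4,6-trihydroxy-3-(ArO)benzoic acid | OC(=O)c1c(O)cc(O)c(Oc4c(Oc5cc(OC)c(OC)c(Oc6cc(OC)c(OC)c(OC)c6Oc6cc(OC)c(OC)c(OC)c6)c5)cc(OC)c(OC)c4OC)c1O | intermediate (not isolated)
23 | 2-(ArO)benzene-1,3,5-triol | Oc1cc(O)c(Oc4c(Oc5cc(OC)c(OC)c(Oc6cc(OC)c(OC)c(OC)c6Oc6cc(OC)c(OC)c(OC)c6)c5)cc(OC)c(OC)c4OC)c(O)c1 | intermediate
24 | 3,5-dihydroxy-4-(ArO)phenyl trifluoromethanesulfonate | O=S(=O)(Oc1cc(O)c(Oc4c(Oc5cc(OC)c(OC)c(Oc6cc(OC)c(OC)c(OC)c6Oc6cc(OC)c(OC)c(OC)c6)c5)cc(OC)c(OC)c4OC)c(O)c1)C(F)(F)F | intermediate
25 | 3,5-dimethoxy-4-(ArO)phenyl trifluoromethanesulfonate | O=S(=O)(Oc1cc(OC)c(Oc4c(Oc5cc(OC)c(OC)c(Oc6cc(OC)c(OC)c(OC)c6Oc6cc(OC)c(OC)c(OC)c6)c5)cc(OC)c(OC)c4OC)c(OC)c1)C(F)(F)F | intermediate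
26 | 4-bromo-2,6-dimethoxyphenol | COc1cc(Br)cc(OC)c1O | starting material
27 | 2-(benzyloxy)-5-bromo-1,3-dimethoxybenzene | COc1cc(Br)cc(OC)c1OCc1ccccc1 | intermediate
28 | 2,4,6-trimethoxyphenol | COc1cc(OC)c(O)c(OC)c1 | starting material
29 | 2-(benzyloxy)-1,3-dimethoxy-5-(2,4,6-trimethoxyphenoxy)benzene | COc1cc(OC)c(Oc2cc(OC)c(OCc3ccccc3)c(OC)c2)c(OC)c1 | intermediate
30 | 2,6-dimethoxy-4-(2,4,6-trimethoxyphenoxy)phenol | COc1cc(OC)c(Oc2cc(OC)c(O)c(OC)c2)c(OC)c1 | intermediate
31 | 6-[2,6-dimethoxy-4-(2,4,6-trimethoxyphenoxy)phenoxy]-2,3,4-trimethoxybenzaldehyde | O=Cc1c(Oc2c(OC)cc(Oc3c(OC)cc(OC)cc3OC)cc2OC)cc(OC)c(OC)c1OC | intermediate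
32 | 6-[2,6-dimethoxy-4-(2,4,6-trimethoxyphenoxy)phenoxy]-2,3,4-trimethoxyphenyl formate | O=COc1c(Oc2c(OC)cc(Oc3c(OC)cc(OC)cc3OC)cc2OC)cc(OC)c(OC)c1OC | intermediate (not isolated)
33 | 6-[2,6-dimethoxy-4-(2,4,6-trimethoxyphenoxy)phenoxy]-2,3,4-trimethoxyphenol | Oc1c(Oc2c(OC)cc(Oc3c(OC)cc(OC)cc3OC)cc2OC)cc(OC)c(OC)c1OC | intermediate
34 | henicosa-O-methyl ether of CNP0309601.0 (every hydroxyl of 35 as a methyl ether) | COc1cc(OC)c(Oc2cc(OC)c(Oc3cc(OC)c(OC)c(OC)c3Oc3cc(OC)c(Oc4c(Oc5cc(OC)c(OC)c(Oc6cc(OC)c(OC)c(OC)c6Oc6cc(OC)c(OC)c(OC)c6)c5)cc(OC)c(OC)c4OC)c(OC)c3)c(OC)c2)c(OC)c1 | intermediate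
35 | CNP0309601.0 | Oc1cc(O)c(Oc2cc(O)c(Oc3cc(O)c(O)c(O)c3Oc3cc(O)c(Oc4c(Oc5cc(O)c(O)c(Oc6cc(O)c(O)c(O)c6Oc6cc(O)c(O)c(O)c6)c5)cc(O)c(O)c4O)c(O)c3)c(O)c2)c(O)c1 | target

## Step count and risk assessment

Total: 19 steps. Longest linear sequence: 13 steps (steps 1, 2, 3, 4, 6, 7, 8, 9, 10, 11, 12, 18, 19). Step 5 feeds both branches, and the A-B-C branch (steps 13 to 17) joins at step 18.

**Step 9 (key step, proposed new method).**
- What may go wrong: proton transfer from 17 to the enolate of 18 may outrun acylation, so that the first Claisen condensation stalls. Acylation at an enol oxygen may divert material into a lactone that reopens too slowly. Self-condensation of 18 may compete at the temperature needed.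
- Fallback (known reaction types, acylation and ring closure separated): malonate 17 is saponified (LiOH, THF–H2O, 0 °C) to 2-(ArO)malonic acid F1. This is converted with oxalyl chloride and catalytic DMF into 2-(ArO)malonyl dichloride F2. F2 is condensed with 18 under soft enolisation (MgCl2, Et3N, MeCN, 0 °C to rt), the known route from malonyl dichlorides and β-keto esters to 4-hydroxy-2-pyranones, to give methyl 3-(ArO)-4-hydroxy-6-(2-methoxy-2-oxoethyl)-2-oxo-2H-pyran-5-carboxylate F3. Treatment of the pyranone with Mg(OMe)2 in refluxing MeOH, the known pyranone-to-phloroglucinol isomerisation, opens the lactone to the same chain 19 and closes it at carbon. The route is rejoined at 20.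

**Step 11.**
- What may go wrong: loss of site selectivity, that is sulfonylation of a hydroxyl next to the aryloxy group, or double sulfonylation, because the discrimination rests on steric shielding alone.
- Fallback (protecting-group relay with a far bulkier, removable electrophile): triol 23 is silylated with iPr3SiCl and imidazole (DMF, −20 °C) to 2-(ArO)-5-[(triisopropylsilyl)oxy]benzene-1,3-diol F4. Wrong isomers can be desilylated and recycled. Methylation (MeI, K2CO3, acetone) gives [3,5-dimethoxy-4-(ArO)phenoxy]triisopropylsilane F5. Bu4NF in THF releases 3,5-dimethoxy-4-(ArO)phenol F6, and Tf2O with pyridine in CH2Cl2 at 0 °C returns the route to 25.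

**Step 18.**
- What may go wrong: slow reductive elimination from the crowded aryl(aryloxy)palladium intermediate, so that transfer of the triflyl group from 25 to the phenoxide of 33 (S–O cleavage) takes over.
- Fallback (polarity of ring D reversed, no triflate present in the coupling): triflate 25 is borylated with B2(OH)4 (Pd(OAc)2, 2-dicyclohexylphosphino-2′,4′,6′-triisopropylbiphenyl, KOAc, EtOH, 80 °C) to [3,5-dimethoxy-4-(ArO)phenyl]boronic acid F7. F7 is joined to phenol 33 by Chan–Lam oxidative coupling (Cu(OAc)2, pyridine, 4 Å molecular sieves, CH2Cl2, air, rt), a reaction known to accept di-ortho-substituted phenols. The route is rejoined at 34.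

**Step 19.**
- What may go wrong: incomplete cleavage at some of the twenty-one methyl ethers, and oxidative or acid-induced degradation of the free polyphenol during isolation.
- Fallback (derivatise, purify, release): 34 is treated with BBr3 as in step 19. After the methanol quench and evaporation, the crude product is acetylated (Ac2O, pyridine) to the henicosaacetate of CNP0309601.0 F8, which is stable to air and silica and can be separated from partly methylated congeners. Hydrazinolysis (N2H4·H2O, MeCN–MeOH, 0 °C, argon) then releases 35 under non-oxidising, nearly neutral conditions.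

## Further compounds

F1 | step 9 | 2-(ArO)malonic acid | OC(=O)C(Oc1c(Oc2cc(OC)c(OC)c(Oc3cc(OC)c(OC)c(OC)c3Oc3cc(OC)c(OC)c(OC)c3)c2)cc(OC)c(OC)c1OC)C(=O)O
F2 | step 9 | 2-(ArO)malonyl dichloride | ClC(=O)C(Oc1c(Oc2cc(OC)c(OC)c(Oc3cc(OC)c(OC)c(OC)c3Oc3cc(OC)c(OC)c(OC)c3)c2)cc(OC)c(OC)c1OC)C(=O)Cl
F3 | step 9 | methyl 3-(ArO)-4-hydroxy-6-(2-methoxy-2-oxoethyl)-2-oxo-2H-pyran-5-carboxylate | COC(=O)Cc1oc(=O)c(Oc4c(Oc5cc(OC)c(OC)c(Oc6cc(OC)c(OC)c(OC)c6Oc6cc(OC)c(OC)c(OC)c6)c5)cc(OC)c(OC)c4OC)c(O)c1C(=O)OC
F4 | step 11 | 2-(ArO)-5-[(triisopropylsilyl)oxy]benzene-1,3-diol | CC(C)[Si](Oc1cc(O)c(Oc4c(Oc5cc(OC)c(OC)c(Oc6cc(OC)c(OC)c(OC)c6Oc6cc(OC)c(OC)c(OC)c6)c5)cc(OC)c(OC)c4OC)c(O)c1)(C(C)C)C(C)C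
F5 | step 11 | [3,5-dimethoxy-4-(ArO)phenoxy]triisopropylsilane | CC(C)[Si](Oc1cc(OC)c(Oc4c(Oc5cc(OC)c(OC)c(Oc6cc(OC)c(OC)c(OC)c6Oc6cc(OC)c(OC)c(OC)c6)c5)cc(OC)c(OC)c4OC)c(OC)c1)(C(C)C)C(C)C
F6 | step 11 | 3,5-dimethoxy-4-(ArO)phenol | Oc1cc(OC)c(Oc4c(Oc5cc(OC)c(OC)c(Oc6cc(OC)c(OC)c(OC)c6Oc6cc(OC)c(OC)c(OC)c6)c5)cc(OC)c(OC)c4OC)c(OC)c1
F7 | step 18 | [3,5-dimethoxy-4-(ArO)phenyl]boronic acid | OB(O)c1cc(OC)c(Oc4c(Oc5cc(OC)c(OC)c(Oc6cc(OC)c(OC)c(OC)c6Oc6cc(OC)c(OC)c(OC)c6)c5)cc(OC)c(OC)c4OC)c(OC)c1
F8 | step 19 | henicosaacetate of CNP0309601.0 (every hydroxyl of 35 as an acetate) | CC(=O)Oc1cc(OC(C)=O)c(Oc2cc(OC(C)=O)c(Oc3cc(OC(C)=O)c(OC(C)=O)c(OC(C)=O)c3Oc3cc(OC(C)=O)c(Oc4c(Oc5cc(OC(C)=O)c(OC(C)=O)c(Oc6cc(OC(C)=O)c(OC(C)=O)c(OC(C)=O)c6Oc6cc(OC(C)=O)c(OC(C)=O)c(OC(C)=O)c6)c5)cc(OC(C)=O)c(OC(C)=O)c4OC(C)=O)c(OC(C)=O)c3)c(OC(C)=O)c2)c(OC(C)=O)c1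
A1 | alternative 1 | permethylated octamer carrying formyl groups in place of four methoxy groups (rings C, E, G and H) | COc1cc(OC)c(Oc2cc(OC)c(Oc3cc(OC)c(C=O)c(OC)c3Oc3cc(OC)c(Oc4c(Oc5cc(OC)c(OC)c(Oc6cc(OC)c(C=O)c(OC)c6Oc6cc(OC)c(C=O)c(OC)c6)c5)cc(C=O)c(OC)c4OC)c(OC)c3)c(OC)c2)c(OC)c1
A2 | alternative 1 | octamer tetraphenol with all other hydroxyls as methyl ethers | COc1cc(OC)c(Oc2cc(OC)c(Oc3cc(OC)c(O)c(OC)c3Oc3cc(OC)c(Oc4c(Oc5cc(OC)c(OC)c(Oc6cc(OC)c(O)c(OC)c6Oc6cc(OC)c(O)c(OC)c6)c5)cc(O)c(OC)c4OC)c(OC)c3)c(OC)c2)c(OC)c1
A3 | alternative 2 | 4-[(tert-butyldimethylsilyl)oxy]-4-{1-[2,6-dimethoxy-4-(2,4,6-trimethoxyphenoxy)phenoxy]ethenyl}-2,3-dimethoxycyclobut-2-en-1-one | COC1=C(OC)C(O[Si](C)(C)C(C)(C)C)(C(=C)Oc2c(OC)cc(Oc3c(OC)cc(OC)cc3OC)cc2OC)C1=O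
A4 | alternative 2 | A-B-C trimer with free ring C phenol and silyl ether at the future ether carbon to ring D | Oc1cc(Oc2c(OC)cc(Oc3c(OC)cc(OC)cc3OC)cc2OC)c(O[Si](C)(C)C(C)(C)C)c(OC)c1OC
A5 | alternative 3 | 1-(ethynyloxy)-3,4,5-trimethoxy-2-(3,4,5-trimethoxyphenoxy)benzene | C#COc1cc(OC)c(OC)c(OC)c1Oc1cc(OC)c(OC)c(OC)c1
A6 | alternative 3 | 2,3-dimethoxycyclobut-2-en-1-one | COC1=C(OC)C(=O)C1
A7 | alternative 3 | F-G-H trimer phenol (identical with 9) | Oc1cc(OC)c(OC)c(Oc2cc(OC)c(OC)c(OC)c2Oc2cc(OC)c(OC)c(OC)c2)c1
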